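We are given no constants, so we read what we can from the runs, in which Dx turns Gu into Ze.

| setting | north-east | south | east | flask |
|---|---|---|---|---|
| Gu | 0.067 M | 0.15 M | 0.10 M | 0.10 M |
| Dx | 31 µM | 31 µM | 16 µM | 31 µM |
| remark | run made earlier | run made earlier | run made earlier |  |

| run | time / min | Ze / % | Gu / % |
|---|---|---|---|
| north-east | 4.00 | 7 | 92 |
| north-east | 8.00 | 16 | 85 |
| north-east | 15.0 | 26 | 75 |
| north-east | 25.0 | 34 | 63 |
| north-east | 50.0 | 52 | 49 |
| south | 10.0 | 19 | 77 |
| south | 20.0 | 40 | 60 |
| south | 30.0 | 55 | 47 |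
| south | 40.0 | 61 | 40 |
| south | 50.0 | 66 | 34 |
| east | 4.00 | 5 | 94 |
| east | 8.00 | 14 | 88 |
| east | 15.0 | 18 | 82 |
| east | 25.0 | 30 | 65 |
| east | 50.0 | 48 | 52 |

(standard deviation of a reading: 1.5 percentage points)

1. apparent order in Dx when 30 % of the Gu are converted (percent change of the rate of making Ze for one percent more Dx charged)

Straight lines between readings put 30 % Ze at 20.0 min in the north-east run and 15.2 min in the south run. Their geometric mean, 17.5 min, stands in for the flask, whose Gu charge lies between theirs. The east run, with less Dx than the flask, takes 25.0 min. We call the flask's Dx charge over the east charge the charge ratio g, 1.94, and our reckoned order n is ln(time ratio)/ln g, or 0.543, a loose reading.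

An order below one suggests a pre-equilibrium in which Dx pairs with itself. With charge C, free Dx x and pairing constant K, C = x + 2K·x·x. If the rate follows x, then n = 1/(2 − f), where f = x/C, and n falls from one towards 0.5 as f falls.

The forecast, from the same runs, is 0.55, "perhaps a half-order enzyme association".

The flask gives 0.69. After 20.0 min the flask holds 54.0 % of its catalyst as free Dx and 46.0 % as the pair Ly.

    2 Dx ⇌ Ly, settled at all times (K = 25400 L mol⁻¹)
    Gu + Dx → Ze + Dx, rate k2*[Gu]^2.5*[Dx]/(1 + ([Gu]/Kh2)^2.5) (0.0978 M, k = 1690 L²·⁵ mol⁻²·⁵ s⁻¹)

In the east run, the pairing constant leaves 10.5 µM of Dx free, against 16.7 µM in the flask, so between these two charges free Dx goes as the charge ratio g raised to the power 0.713.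

Readings and results were generated by integration for an exercise; the scatter is artificial.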